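**Retrosynthetic overview**
- Ring A is the cyclohexene (C1 alkyne-bearing sp2 carbon, C2 olefinic CH, C3 acetoxy carbon, C4 methoxy carbon, C5 and C6 carbinol carbons, C6 next to C1). Target ⇐ C3 carbinol ⇐ C3 ketone (enone of ring A): reduction directed by the C5 hydroxyl, then acetylation of C3–OH while the cis C5/C6 diol is masked as a transient boronate.
- Enone ⇐ one-flask [3+3] annulation that makes C4–C5 (aldol) and C1=C2 (carbanion opening of an alkynyl oxirane, then loss of PhSOH) from a keto sulfoxide (C2–C3–C4, OMe already on C4) and an epoxy aldehyde (C5–C6–C1, complete side chain attached).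
- Enabling feature: with C3 as a ketone, C5–OH is an aldol hydroxyl and C4 and C2 are both nucleophilic; the C6–OH/C1 pair is the remnant of an oxirane bridging C6 and C1, so O5–C5–C6(O6)–C1 maps onto an α,β-epoxy aldehyde used as 1,3-bis-electrophile. The phenylsulfinyl group on C2 activates and is expelled in the same step.
- Epoxy aldehyde ⇐ asymmetric epoxidation and oxidation of a dienynediol ⇐ Sonogashira coupling of a 2-bromo-1,4-diene (from a Stille allyl–vinyl coupling) with an enynol.
- Ring order: oxirane (temporary, step 4), ring A (step 7, consuming the oxirane), dioxaborolane (transient, step 9).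

Key step: step 7

Remark: the keto sulfoxide is used racemic at sulfur; the sulfur and C2 configurations of the intermediates are not controlled, because both centres are erased when PhSOH is lost.
Remark: (2E)-pent-2-en-4-yn-1-ol is taken as the commercially supplied E isomer.
Remark: in step 7 one equivalent of the dianion is spent as base on the tertiary hydroxyl of the aldehyde, hence the excess; it is re-protonated on quench.

Step 1
Reactants: 1 2-methylbut-3-yn-2-ol
Product: 2 (3E)-2-methyl-4-(tributylstannyl)but-3-en-2-ol
Conditions: Bu3SnH, PdCl2(PPh3)2 (cat.), THF, 0 °C to rt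
Reagents that add atoms: tributyltin hydride CCCC[SnH](CCCC)CCCC
Why: Palladium-catalysed hydrostannation is a syn addition of Sn–H across the terminal alkyne, and the bulky tertiary carbinol should steer tin to the terminal carbon, giving the E-vinylstannane.

Step 2
Reactants: 2 (3E)-2-methyl-4-(tributylstannyl)but-3-en-2-ol; 3 2,3-dibromoprop-1-ene
Product: 4 (3E)-6-bromo-2-methylhepta-3,6-dien-2-ol
Conditions: Pd2(dba)3 (cat.), AsPh3, DMF, 40 °C
Reagents that add atoms: none
Why: Stille coupling in which palladium should insert into the allylic C–Br bond of 3 much faster than into its vinylic C–Br bond, so the E-vinyl group is transferred with retention of geometry and the 2-bromoalkene survives for step 3.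

Step 3
Reactants: 4 (3E)-6-bromo-2-methylhepta-3,6-dien-2-ol; 5 (2E)-pent-2-en-4-yn-1-ol
Product: 6 (2E,8E)-10-methyl-6-methylideneundeca-2,8-dien-4-yne-1,10-diol
Conditions: Pd(PPh3)4 (cat.), CuI (cat.), iPr2NH, THF, 40 °C
Reagents that add atoms: none
Why: Sonogashira coupling of the 2-bromoalkene with the terminal alkyne should build the 2-substituted 1,3-enyne of the side chain, with both free hydroxyls and both E-alkenes tolerated.

Step 4
Reactants: 6 (2E,8E)-10-methyl-6-methylideneundeca-2,8-dien-4-yne-1,10-diol
Product: 7 {(2R,3R)-3-[(5E)-7-hydroxy-7-methyl-3-methylideneoct-5-en-1-yn-1-yl]oxiran-2-yl}methanol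
Conditions: Ti(OiPr)4, D-(−)-diisopropyl tartrate, tBuOOH, 4 Å MS, CH2Cl2, −20 °C
Reagents that add atoms: tert-butyl hydroperoxide CC(C)(C)OO
Why: Sharpless asymmetric epoxidation should act only on the alkene of the primary allylic alcohol (the tertiary allylic alcohol and the 1,1-disubstituted alkene are very poor substrates), and the D-tartrate ligand should deliver oxygen to the face that gives the (2R,3R)-oxirane, which fixes the future C6.

Step 5
Reactants: 7 {(2R,3R)-3-[(5E)-7-hydroxy-7-methyl-3-methylideneoct-5-en-1-yn-1-yl]oxiran-2-yl}methanol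
Product: 8 (2S,3R)-3-[(5E)-7-hydroxy-7-methyl-3-methylideneoct-5-en-1-yn-1-yl]oxirane-2-carbaldehyde
Conditions: TEMPO (cat.), PhI(OAc)2, CH2Cl2, rt
Reagents that add atoms: none
Why: The oxoammonium-mediated oxidation (TEMPO/PhI(OAc)2) should convert the primary alcohol into the aldehyde without opening the oxirane, epimerising its α-carbon or touching the tertiary alcohol.

Step 6
Reactants: 9 methyl methoxyacetate; 10 methyl phenyl sulfoxide
Product: 11 1-methoxy-3-(phenylsulfinyl)propan-2-one
Conditions: LiN(iPr)2 (2.1 equiv), THF, −78 to 0 °C; AcOH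
Reagents that add atoms: none
Why: Claisen-type acylation of the α-lithio sulfoxide by the ester should give the β-keto sulfoxide, the second equivalent of base being consumed by its acidic C2–H, and no carbon stereocentre is formed.

Step 7
Reactants: 8 (2S,3R)-3-[(5E)-7-hydroxy-7-methyl-3-methylideneoct-5-en-1-yn-1-yl]oxirane-2-carbaldehyde; 11 1-methoxy-3-(phenylsulfinyl)propan-2-one
Product: 14 (4S,5S,6R)-4,5-dihydroxy-3-[(5E)-7-hydroxy-7-methyl-3-methylideneoct-5-en-1-yn-1-yl]-6-methoxycyclohex-2-en-1-one, via epoxy aldol adduct 12 (not isolated), via cyclic keto sulfoxide 13 (not isolated)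
Conditions: 11 (2.2 equiv), LiN(iPr)2 (4.4 equiv), THF, −78 °C; then 8, −78 °C to rt; AcOH; PhMe, 60 °C
Reagents that add atoms: none
Why: Proposed new method: the 1,3-dianion of 11 should add through its γ-carbon C4 to the aldehyde carbon C5 of 8 (aldol, bond C4–C5); the sulfinyl-stabilised enolate carbon C2 that remains should then attack the oxirane at its propargylic carbon C1 in an SN2 6-endo epoxide opening that closes ring A and frees O6 as the C6 hydroxyl, and after neutralisation the β-keto sulfoxide 13 should lose PhSOH by thermal syn-elimination across C2–C1, so that bond C1=C2 is completed in the same flask. The closest known reaction types are the γ-aldol of β-keto sulfoxide dianions, the intramolecular alkylation of stabilised carbanions by epoxides and the sulfoxide syn-elimination to enones; their merger into one [3+3] annulation with an α,β-epoxy aldehyde as 1,3-bis-electrophile is what is new. C5 should be set by attack on the aldehyde anti to the oxirane C–O bond in the non-chelated staggered transition state (5,6-erythro, that is cis in the ring), and C4 by a lithium-chelated Z-enolate reacting through a closed chair transition state (4,5-syn, that is trans in the ring); C6 is carried over unchanged from the oxirane, while C1, C2 and sulfur are stereochemically erased. The step needs γ- before α-attack of the dianion (the γ-carbanion is the more basic and more nucleophilic site), opening at C1 and not at C6 (C1 is propargylic and remote from the alkoxide, C6 is deactivated by the adjacent C5–O bond and would give a five-membered ring), and elimination towards C1 (the only β-hydrogen of the sulfoxide, made labile by the alkyne).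

Step 8
Reactants: 14 (4S,5S,6R)-4,5-dihydroxy-3-[(5E)-7-hydroxy-7-methyl-3-methylideneoct-5-en-1-yn-1-yl]-6-methoxycyclohex-2-en-1-one
Product: 15 (1S,2S,3S,4S)-6-[(5E)-7-hydroxy-7-methyl-3-methylideneoct-5-en-1-yn-1-yl]-3-methoxycyclohex-5-ene-1,2,4-triol
Conditions: Me4NBH(OAc)3, MeCN/AcOH (1:1), −20 °C
Reagents that add atoms: none
Why: Hydroxyl-directed (Evans–Saksena) reduction in which the C5 hydroxyl should exchange onto boron and deliver hydride intramolecularly to the C3 carbonyl from its own face, giving the C3 carbinol anti to C5–OH (cis to C4–OMe), while this mild hydride should leave the enyne and the alkenes alone.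

Step 9
Reactants: 15 (1S,2S,3S,4S)-6-[(5E)-7-hydroxy-7-methyl-3-methylideneoct-5-en-1-yn-1-yl]-3-methoxycyclohex-5-ene-1,2,4-triol
Product: 18 (1S,4S,5S,6R)-4,5-dihydroxy-3-[(5E)-7-hydroxy-7-methyl-3-methylideneoct-5-en-1-yn-1-yl]-6-methoxycyclohex-2-en-1-yl acetate, via phenylboronate 16 (not isolated), via acetylated phenylboronate 17 (not isolated)
Conditions: PhB(OH)2 (1.05 equiv), 4 Å MS, CH2Cl2, rt; Ac2O, pyridine, 0 °C; pinacol, rt
Reagents that add atoms: acetic anhydride CC(=O)OC(C)=O
Why: Regioselective acylation under transient boronate protection, in which PhB(OH)2 should esterify only the cis C5/C6 diol as a five-membered dioxaborolane (the trans-1,3 pair C3/C5 and the tertiary carbinol cannot form a cyclic ester), Ac2O/pyridine should then acetylate the remaining secondary C3 hydroxyl with retention (the tertiary alcohol is inert without DMAP), and transesterification to pinacol should release the diol without acyl migration because C4 carries OMe.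

**Compound list**
1 | 2-methylbut-3-yn-2-ol | CC(C)(O)C#C | starting material
2 | (3E)-2-methyl-4-(tributylstannyl)but-3-en-2-ol | CCCC[Sn](CCCC)(CCCC)/C=C/C(C)(C)O | intermediate
3 | 2,3-dibromoprop-1-ene | C=C(Br)CBr | starting material
4 | (3E)-6-bromo-2-methylhepta-3,6-dien-2-ol | C=C(Br)C/C=C/C(C)(C)O | intermediate
5 | (2E)-pent-2-en-4-yn-1-ol | OC/C=C/C#C | starting material
6 | (2E,8E)-10-methyl-6-methylideneundeca-2,8-dien-4-yne-1,10-diol | OC/C=C/C#CC(=C)C/C=C/C(C)(C)O | intermediate
7 | {(2R,3R)-3-[(5E)-7-hydroxy-7-methyl-3-methylideneoct-5-en-1-yn-1-yl]oxiran-2-yl}methanol | OC[C@H]1O[C@@H]1C#CC(=C)C/C=C/C(C)(C)O | intermediate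
8 | (2S,3R)-3-[(5E)-7-hydroxy-7-methyl-3-methylideneoct-5-en-1-yn-1-yl]oxirane-2-carbaldehyde | O=C[C@H]1O[C@@H]1C#CC(=C)C/C=C/C(C)(C)O | intermediate
9 | methyl methoxyacetate | COCC(=O)OC | starting material
10 | methyl phenyl sulfoxide | CS(=O)c1ccccc1 | starting material
11 | 1-methoxy-3-(phenylsulfinyl)propan-2-one (racemic at sulfur) | COCC(=O)CS(=O)c1ccccc1 | intermediate
12 | (3R,4S)-4-hydroxy-3-methoxy-4-{(2R,3R)-3-[(5E)-7-hydroxy-7-methyl-3-methylideneoct-5-en-1-yn-1-yl]oxiran-2-yl}-1-(phenylsulfinyl)butan-2-one (epoxy aldol adduct, mixture at sulfur, not isolated) | O=S(c1ccccc1)CC(=O)[C@H](OC)[C@@H](O)[C@H]2O[C@@H]2C#CC(=C)C/C=C/C(C)(C)O | intermediate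
13 | (3S,4S,5S,6R)-4,5-dihydroxy-3-[(5E)-7-hydroxy-7-methyl-3-methylideneoct-5-en-1-yn-1-yl]-6-methoxy-2-(phenylsulfinyl)cyclohexan-1-one (cyclic keto sulfoxide, mixture at C2 and at sulfur, not isolated) | O=C1C(S(=O)c2ccccc2)[C@@H](C#CC(=C)C/C=C/C(C)(C)O)[C@H](O)[C@H](O)[C@H]1OC | intermediate
14 | (4S,5S,6R)-4,5-dihydroxy-3-[(5E)-7-hydroxy-7-methyl-3-methylideneoct-5-en-1-yn-1-yl]-6-methoxycyclohex-2-en-1-one | C=C(C#CC1=CC(=O)[C@H](OC)[C@@H](O)[C@H]1O)C/C=C/C(C)(C)O | intermediate
15 | (1S,2S,3S,4S)-6-[(5E)-7-hydroxy-7-methyl-3-methylideneoct-5-en-1-yn-1-yl]-3-methoxycyclohex-5-ene-1,2,4-triol | C=C(C#CC1=C[C@H](O)[C@H](OC)[C@@H](O)[C@H]1O)C/C=C/C(C)(C)O | intermediate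
16 | cyclic phenylboronate of 15 across the cis C5/C6 diol (2-phenyl-1,3,2-dioxaborolane fused to ring A, C3–OH free, not isolated) | C=C(C#CC1=C[C@H](O)[C@H](OC)[C@H]2OB(c3ccccc3)O[C@@H]12)C/C=C/C(C)(C)O | intermediate
17 | C3 acetate of phenylboronate 16 (not isolated) | C=C(C#CC1=C[C@H](OC(C)=O)[C@H](OC)[C@H]2OB(c3ccccc3)O[C@@H]12)C/C=C/C(C)(C)O | intermediate
18 | (1S,4S,5S,6R)-4,5-dihydroxy-3-[(5E)-7-hydroxy-7-methyl-3-methylideneoct-5-en-1-yn-1-yl]-6-methoxycyclohex-2-en-1-yl acetate | C=C(C#CC1=C[C@H](OC(C)=O)[C@H](OC)[C@@H](O)[C@H]1O)C/C=C/C(C)(C)O | target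

**Step count:** 9 steps in total; longest linear sequence 8 steps (steps 1, 2, 3, 4, 5, 7, 8, 9).

**Steps most likely to fail**

Step 7 (fallback sets out from 8 and 11 and returns at 14). The lithium aldol may discriminate poorly between the two aldehyde faces or between enolate geometries. The enolate may open the oxirane at C6 (five-membered ring) or not at all while the aldolate reverts. The β-hydroxy enone may dehydrate and aromatise on heating. The fallback uses known reaction types, separates the events and changes the ring closure from anionic epoxide opening to a Nicholas reaction. The dianion of 11 is added to 8 at −78 °C and quenched cold, so that aldol adduct 12 is isolated and freed from its diastereomers. Co2(CO)8 in CH2Cl2 then converts its alkyne into the hexacarbonyldicobalt complex of 12 F1. BF3·OEt2 at −78 °C ionises the oxirane at C1 to the cobalt-stabilised propargylic cation, which is trapped by the enol carbon C2 of the keto sulfoxide to give the hexacarbonyldicobalt complex of the cyclised keto sulfoxide F2; here the cation, not a ring-size preference, fixes the regiochemistry. (NH4)2Ce(NO3)6 in acetone removes cobalt to give the cyclic keto sulfoxide as a C1 epimer mixture F3, which on warming in PhMe loses PhSOH and rejoins the route at 14.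

Step 4 (fallback sets out from 6 and returns at 8). The electron-poor enyne alkene may be epoxidised slowly while the tertiary carbinol ties up titanium, and the Lewis-acidic medium may open the alkynyl oxirane. The fallback replaces electrophilic by nucleophilic epoxidation. MnO2 in CH2Cl2 oxidises only the primary allylic alcohol of 6 to (2E,8E)-10-hydroxy-10-methyl-6-methylideneundeca-2,8-dien-4-ynal F4. Iminium-catalysed epoxidation with aqueous H2O2 and (S)-α,α-bis[3,5-bis(trifluoromethyl)phenyl]prolinol trimethylsilyl ether in CH2Cl2 (the catalyst antipode expected to give the (2S,3R)-oxirane) then delivers 8 directly, so that step 5 is not needed.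

Step 8 (fallback sets out from 14 and returns at 18). Boron may be carried by the C6 hydroxyl instead of the C5 hydroxyl, or undirected hydride attack may compete, eroding the facial selectivity at C3; the acidic medium may also ionise the allylic alcohols. The fallback replaces substrate direction by reagent control. 2,2-Dimethoxypropane and pyridinium p-toluenesulfonate convert 14 into the C5/C6 acetonide of 14 F5. Corey–Bakshi–Shibata reduction with the appropriate enantiomer of 2-methyl-CBS-oxazaborolidine and catecholborane gives the C5/C6 acetonide of 15 F6; the catalyst antipode is chosen on the model in which the alkenyl arm is the large group, and both antipodes are equally available. Ac2O and pyridine give the C5/C6 acetonide of 18 F7, and 80% aqueous AcOH at 40 °C removes the acetonide to arrive at 18, which replaces steps 8 and 9.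

**Further compounds**
F1 | step 7 | hexacarbonyldicobalt complex of 12 (alkyne-bridged Co2(CO)6) | O=S(c1ccccc1)CC(=O)[C@H](OC)[C@@H](O)[C@H]2O[C@@H]2C45C6(C(=C)C/C=C/C(C)(C)O)[Co]4(=C=O)(=C=O)(=C=O)[Co]56(=C=O)(=C=O)=C=O
F2 | step 7 | hexacarbonyldicobalt complex of the cyclised keto sulfoxide (C1, C2 and sulfur unassigned) | O=C1C(S(=O)c2ccccc2)C(C45C6(C(=C)C/C=C/C(C)(C)O)[Co]4(=C=O)(=C=O)(=C=O)[Co]56(=C=O)(=C=O)=C=O)[C@H](O)[C@H](O)[C@H]1OC
F3 | step 7 | cyclic keto sulfoxide as a C1 epimer mixture (13 without defined C1) | O=C1C(S(=O)c2ccccc2)C(C#CC(=C)C/C=C/C(C)(C)O)[C@H](O)[C@H](O)[C@H]1OC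
F4 | step 4 | (2E,8E)-10-hydroxy-10-methyl-6-methylideneundeca-2,8-dien-4-ynal | O=C/C=C/C#CC(=C)C/C=C/C(C)(C)O
F5 | step 8 | C5/C6 acetonide of 14 | C=C(C#CC1=CC(=O)[C@H](OC)[C@H]2OC(C)(C)O[C@@H]12)C/C=C/C(C)(C)O
F6 | step 8 | C5/C6 acetonide of 15 | C=C(C#CC1=C[C@H](O)[C@H](OC)[C@H]2OC(C)(C)O[C@@H]12)C/C=C/C(C)(C)O
F7 | step 8 | C5/C6 acetonide of 18 | C=C(C#CC1=C[C@H](OC(C)=O)[C@H](OC)[C@H]2OC(C)(C)O[C@@H]12)C/C=C/C(C)(C)O
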